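The plan rests on cutting the two aryl–CH2 bonds at once. In the target, C6 of the salicylic acid ring (ring B) and C6' of the 4-methoxysalicyloyl ring (ring A) carry identical n-heptyl groups, each ortho to a carbonyl-bearing carbon (C1, C1'). One alkylzinc reagent can therefore install both chains on a 6,6'-dibromo depside in a single twofold Negishi coupling. That precursor is the tribenzyl-protected depside, built from one aldehyde, 2-bromo-4,6-dimethoxybenzaldehyde: ring A by ortho-demethylation, benzylation and oxidation, ring B by acylating the para hydroxyl of the fully demethylated aldehyde, so no temporary protecting group is needed. Hydrogenolysis of the three benzyl groups ends the route.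

Key step: step 10

Remark: the target has no stereogenic element, so there is no enantiomer to select and no stereocentre to set. Primed locants refer to ring A (benzoyl ring), unprimed ones to ring B (benzoic acid ring).

Step 1
Reactants: 1 1-bromo-3,5-dimethoxybenzene
Product: 3 2-bromo-4,6-dimethoxybenzaldehyde, via aryl iminium salt 2 (not isolated)
Conditions: POCl3, DMF, 0 → 90 °C; then ice-water, rt
Reagents that add atoms: N,N-dimethylformamide, CN(C)C=O (formyl carbon; also the Me2N group of 2); phosphoryl chloride, ClP(Cl)(Cl)=O (counter-ion of 2 only); water, O (carbonyl oxygen of 3)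
Why: Vilsmeier–Haack formylation: the chloroiminium ion made from DMF and POCl3 should attack C2, para to one methoxy group and ortho to the other, in preference to C4 between both methoxy groups, and water then hydrolyses iminium salt 2 to the aldehyde, any minor 4-bromo-2,6-dimethoxy isomer being removable by crystallisation.

Step 2
Reactants: 3 2-bromo-4,6-dimethoxybenzaldehyde
Product: 5 2-bromo-6-hydroxy-4-methoxybenzaldehyde, via aryloxydichloroborane 4 (not isolated)
Conditions: BCl3 (1.2 equiv), CH2Cl2, −78 → 0 °C; then H2O
Reagents that add atoms: boron trichloride, ClB(Cl)Cl (boron and chlorine of intermediate 4 only; nothing of it remains in 5)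
Why: Chelation-directed Lewis-acid ether cleavage: boron binds the formyl oxygen together with the neighbouring methoxy oxygen, so chloride removes only the ortho methyl group, while the para methoxy group cannot chelate and stays in place at low temperature.

Step 3
Reactants: 5 2-bromo-6-hydroxy-4-methoxybenzaldehyde; 6 benzyl bromide
Product: 7 2-(benzyloxy)-6-bromo-4-methoxybenzaldehyde
Conditions: BnBr, K2CO3, DMF, rt
Reagents that add atoms: benzyl bromide (6), BrCc1ccccc1
Why: Williamson ether synthesis: the acidic ortho-formyl phenol is deprotonated by carbonate and alkylated by the reactive benzylic bromide, and nothing else in 5 is nucleophilic.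

Step 4
Reactants: 7 2-(benzyloxy)-6-bromo-4-methoxybenzaldehyde
Product: 8 2-(benzyloxy)-6-bromo-4-methoxybenzoic acid
Conditions: NaClO2, NaH2PO4, 2-methyl-2-butene, t-BuOH/THF/H2O, rt
Reagents that add atoms: sodium chlorite, [Na+].[O-]Cl=O
Why: Pinnick oxidation: chlorous acid adds to the aldehyde and fragments to the acid under buffered, mildly acidic conditions that spare the benzyl ether and aryl bromide, while 2-methyl-2-butene traps hypochlorous acid so that the electron-rich ring is not chlorinated.

Step 5
Reactants: 3 2-bromo-4,6-dimethoxybenzaldehyde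
Product: 10 2-bromo-4,6-dihydroxybenzaldehyde, via bis(dibromoboryl) ether 9 (not isolated)
Conditions: BBr3 (4 equiv), CH2Cl2, −78 °C → rt; then H2O
Reagents that add atoms: boron tribromide, BrB(Br)Br (boron and bromine of intermediate 9 only; nothing of it remains in 10)
Why: Exhaustive Lewis-acid demethylation of aryl methyl ethers: excess BBr3 at room temperature cleaves the chelated ortho and the non-chelated para methoxy group alike, and the aryl bromide and the aldehyde should come through the aqueous work-up unchanged.

Step 6
Reactants: 8 2-(benzyloxy)-6-bromo-4-methoxybenzoic acid; 10 2-bromo-4,6-dihydroxybenzaldehyde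
Product: 12 3-bromo-4-formyl-5-hydroxyphenyl 2-(benzyloxy)-6-bromo-4-methoxybenzoate, via acid chloride 11 (not isolated)
Conditions: (COCl)2, DMF (cat.), CH2Cl2, 0 °C → rt, evaporate; then 10, Et3N (1.1 equiv), DMAP (5 mol %), THF, −10 → 0 °C
Reagents that add atoms: oxalyl chloride, ClC(=O)C(=O)Cl (chlorine of intermediate 11 only; nothing of it remains in 12)
Why: Acid chloride formation followed by DMAP-catalysed O-acylation of a phenol (nucleophilic acyl substitution): in 10 the hydroxyl para to the formyl group is free and the more acidic one, whereas the ortho hydroxyl is locked in a hydrogen bond to the carbonyl, so one equivalent of base and of 11 should esterify the para oxygen only.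

Step 7
Reactants: 12 3-bromo-4-formyl-5-hydroxyphenyl 2-(benzyloxy)-6-bromo-4-methoxybenzoate
Product: 13 4-{[2-(benzyloxy)-6-bromo-4-methoxybenzoyl]oxy}-2-bromo-6-hydroxybenzoic acid
Conditions: NaClO2, NaH2PO4, 2-methyl-2-butene (large excess), t-BuOH/THF/H2O, 0 °C → rt
Reagents that add atoms: sodium chlorite, [Na+].[O-]Cl=O
Why: Pinnick oxidation of a salicylaldehyde: the buffered chlorite medium (about pH 3–4) oxidises the formyl group without touching the hindered aryl ester, and the alkene scavenger protects the free phenol ring from chlorination.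

Step 8
Reactants: 13 4-{[2-(benzyloxy)-6-bromo-4-methoxybenzoyl]oxy}-2-bromo-6-hydroxybenzoic acid; 6 benzyl bromide
Product: 14 benzyl 2-(benzyloxy)-4-{[2-(benzyloxy)-6-bromo-4-methoxybenzoyl]oxy}-6-bromobenzoate
Conditions: BnBr (2.5 equiv), K2CO3 (anhydrous), acetone, reflux
Reagents that add atoms: benzyl bromide (6), BrCc1ccccc1
Why: Twofold Williamson-type O-alkylation (carboxylate first, then the chelated phenol) under anhydrous carbonate/acetone conditions of the kind used to per-alkylate depsides; the depside carbonyl, flanked by two ortho substituents, should be too hindered for attack by the weakly nucleophilic salicylate phenoxide.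

Step 9
Reactants: 15 1-bromoheptane
Product: 16 heptylzinc bromide (THF solution, titrated with iodine)
Conditions: Zn dust (1.5 equiv, activated with cat. BrCH2CH2Br/TMSCl), LiCl, THF, 50 °C
Reagents that add atoms: zinc, [Zn]
Why: Direct oxidative insertion of activated zinc into a primary alkyl bromide, accelerated by LiCl, which dissolves the organozinc as it forms (Knochel-type preparation).

Step 10
Reactants: 14 benzyl 2-(benzyloxy)-4-{[2-(benzyloxy)-6-bromo-4-methoxybenzoyl]oxy}-6-bromobenzoate; 16 heptylzinc bromide
Product: 17 benzyl 2-(benzyloxy)-4-{[2-(benzyloxy)-6-heptyl-4-methoxybenzoyl]oxy}-6-heptylbenzoate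
Conditions: 16 (3 equiv, slow addition), Pd(OAc)2 (5 mol %), SPhos (10 mol %), THF, rt → 45 °C
Reagents that add atoms: heptylzinc bromide (16), CCCCCCC[Zn]Br
Why: Negishi cross-coupling run twice on one substrate: SPhos-ligated Pd(0) inserts into each aryl C–Br bond (both activated by the ortho ester carbonyl), the heptyl group passes from zinc to palladium, and reductive elimination forms the C6–CH2 and C6'–CH2 bonds. The closest known reaction type is the Pd/dialkylbiarylphosphine coupling of ortho-substituted aryl bromides with primary alkylzinc halides, here run with excess reagent so that both sites react. No ring is closed and no stereocentre is created. The step needs chemoselectivity for C–Br over the C(acyl)–O bond of the aryl ester and over carbonyl addition: a palladium–phosphine catalyst at or below 45 °C does not insert into aryl ester C–O bonds, alkylzinc halides do not add to esters, and the depside carbonyl is shielded by its two ortho substituents. β-Hydride elimination, which would give hydrodebrominated arene and heptene, should be held back because the bulky electron-rich ligand makes reductive elimination fast.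

Step 11
Reactants: 17 benzyl 2-(benzyloxy)-4-{[2-(benzyloxy)-6-heptyl-4-methoxybenzoyl]oxy}-6-heptylbenzoate
Product: 18 4-[(2-heptyl-6-hydroxy-4-methoxybenzoyl)oxy]-2-heptyl-6-hydroxybenzoic acid
Conditions: H2 (1 atm), 10% Pd/C, EtOAc, rt
Reagents that add atoms: none
Why: Catalytic hydrogenolysis of the three benzylic C–O bonds over Pd/C in a non-nucleophilic solvent; the aryl ester, the methyl ether and the alkyl chains are inert, and neutral conditions at room temperature avoid decarboxylation of the salicylic acid and alcoholysis of the depside.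

Compound list
1 | 1-bromo-3,5-dimethoxybenzene | COc1cc(Br)cc(OC)c1 | starting material
2 | N-[(2-bromo-4,6-dimethoxyphenyl)methylidene]-N-methylmethanaminium dichlorophosphate | COc1cc(OC)c(C=[N+](C)C)c(Br)c1.[O-]P(=O)(Cl)Cl | intermediate
3 | 2-bromo-4,6-dimethoxybenzaldehyde | COc1cc(OC)c(C=O)c(Br)c1 | intermediate
4 | (3-bromo-2-formyl-5-methoxyphenoxy)dichloroborane | COc1cc(OB(Cl)Cl)c(C=O)c(Br)c1 | intermediate
5 | 2-bromo-6-hydroxy-4-methoxybenzaldehyde | COc1cc(O)c(C=O)c(Br)c1 | intermediate
6 | benzyl bromide | BrCc1ccccc1 | starting material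
7 | 2-(benzyloxy)-6-bromo-4-methoxybenzaldehyde | COc1cc(OCc2ccccc2)c(C=O)c(Br)c1 | intermediate
8 | 2-(benzyloxy)-6-bromo-4-methoxybenzoic acid | COc1cc(OCc2ccccc2)c(C(=O)O)c(Br)c1 | intermediate
9 | 2-bromo-4,6-bis[(dibromoboranyl)oxy]benzaldehyde | O=Cc1c(Br)cc(OB(Br)Br)cc1OB(Br)Br | intermediate
10 | 2-bromo-4,6-dihydroxybenzaldehyde | O=Cc1c(Br)cc(O)cc1O | intermediate
11 | 2-(benzyloxy)-6-bromo-4-methoxybenzoyl chloride | COc1cc(OCc2ccccc2)c(C(Cl)=O)c(Br)c1 | intermediate
12 | 3-bromo-4-formyl-5-hydroxyphenyl 2-(benzyloxy)-6-bromo-4-methoxybenzoate | COc1cc(OCc2ccccc2)c(C(=O)Oc2cc(O)c(C=O)c(Br)c2)c(Br)c1 | intermediate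
13 | 4-{[2-(benzyloxy)-6-bromo-4-methoxybenzoyl]oxy}-2-bromo-6-hydroxybenzoic acid | COc1cc(OCc2ccccc2)c(C(=O)Oc2cc(O)c(C(=O)O)c(Br)c2)c(Br)c1 | intermediate
14 | benzyl 2-(benzyloxy)-4-{[2-(benzyloxy)-6-bromo-4-methoxybenzoyl]oxy}-6-bromobenzoate | Brc1cc(OC(=O)c2c(OCc3ccccc3)cc(OC)cc2Br)cc(OCc2ccccc2)c1C(=O)OCc1ccccc1 | intermediate
15 | 1-bromoheptane | CCCCCCCBr | starting material
16 | heptylzinc bromide | CCCCCCC[Zn]Br | intermediate
17 | benzyl 2-(benzyloxy)-4-{[2-(benzyloxy)-6-heptyl-4-methoxybenzoyl]oxy}-6-heptylbenzoate | CCCCCCCc1cc(OC(=O)c2c(OCc3ccccc3)cc(OC)cc2CCCCCCC)cc(OCc2ccccc2)c1C(=O)OCc1ccccc1 | intermediate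
18 | 4-[(2-heptyl-6-hydroxy-4-methoxybenzoyl)oxy]-2-heptyl-6-hydroxybenzoic acid | CCCCCCCc1cc(OC(=O)c2c(O)cc(OC)cc2CCCCCCC)cc(O)c1C(=O)O | target

Total step count: 11
Longest linear sequence: 9 steps (steps 1, 2, 3, 4, 6, 7, 8, 10, 11). Step 5 (ring B aldehyde) and step 9 (zinc reagent) are side branches.

Steps most likely to fail

1. Step 10. The second coupling may stall, β-hydride elimination may lead to hydrodebromination at one site, or palladium may attack the aryl ester. The fallback sets out from 14 and returns at 18, replacing the sp2–sp3 coupling by an sp2–sp coupling followed by reduction. A twofold Sonogashira reaction of 14 with hept-1-yne (PdCl2(PPh3)2, CuI, Et3N, DMF, 60 °C) should give benzyl 2-(benzyloxy)-4-{[2-(benzyloxy)-6-(hept-1-yn-1-yl)-4-methoxybenzoyl]oxy}-6-(hept-1-yn-1-yl)benzoate F1. Hydrogenation of F1 over Pd/C in EtOAc should then saturate both alkynes and remove the three benzyl groups in one operation, giving 18 directly.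

2. Step 6. The hindered acid chloride may acylate too slowly, or site selectivity between the para and the chelated ortho hydroxyl may be lost, with double acylation as a further risk. The fallback sets out from 10 and returns at 14, building a fully protected ring B phenol before the esterification.
- Selective etherification of the para hydroxyl of 10 (MOMCl, iPr2NEt, CH2Cl2, 0 °C) should give 2-bromo-6-hydroxy-4-(methoxymethoxy)benzaldehyde F2.
- Pinnick oxidation should give 2-bromo-6-hydroxy-4-(methoxymethoxy)benzoic acid F3.
- Double benzylation (BnBr, K2CO3, DMF) should give benzyl 2-(benzyloxy)-6-bromo-4-(methoxymethoxy)benzoate F4.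
- Acetal cleavage (cat. HCl, MeOH/THF, 40 °C) should give benzyl 2-(benzyloxy)-6-bromo-4-hydroxybenzoate F5.
- Acylation of the single free phenol of F5 with acid chloride 11 (Et3N, DMAP, CH2Cl2) leads to 14.

3. Step 8. Under carbonate the chelated salicylate phenoxide may benzylate slowly while the depside ester is cleaved or passed between phenoxides. The fallback sets out from 12 and returns at 14, putting the ether on under neutral conditions before the oxidation.
- Mitsunobu etherification of 12 (BnOH, PPh3, DIAD, THF, 0 °C → rt) should give 3-(benzyloxy)-5-bromo-4-formylphenyl 2-(benzyloxy)-6-bromo-4-methoxybenzoate F6.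
- Pinnick oxidation should give 2-(benzyloxy)-4-{[2-(benzyloxy)-6-bromo-4-methoxybenzoyl]oxy}-6-bromobenzoic acid F7.
- Esterification of the carboxylate alone (BnBr, KHCO3, DMF, rt), with no phenoxide present, leads to 14.

Further compounds
F1 | step 10 | benzyl 2-(benzyloxy)-4-{[2-(benzyloxy)-6-(hept-1-yn-1-yl)-4-methoxybenzoyl]oxy}-6-(hept-1-yn-1-yl)benzoate | CCCCCC#Cc1cc(OC(=O)c2c(OCc3ccccc3)cc(OC)cc2C#CCCCCC)cc(OCc2ccccc2)c1C(=O)OCc1ccccc1
F2 | step 6 | 2-bromo-6-hydroxy-4-(methoxymethoxy)benzaldehyde | COCOc1cc(O)c(C=O)c(Br)c1
F3 | step 6 | 2-bromo-6-hydroxy-4-(methoxymethoxy)benzoic acid | COCOc1cc(O)c(C(=O)O)c(Br)c1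
F4 | step 6 | benzyl 2-(benzyloxy)-6-bromo-4-(methoxymethoxy)benzoate | COCOc1cc(OCc2ccccc2)c(C(=O)OCc2ccccc2)c(Br)c1
F5 | step 6 | benzyl 2-(benzyloxy)-6-bromo-4-hydroxybenzoate | Oc1cc(OCc2ccccc2)c(C(=O)OCc2ccccc2)c(Br)c1
F6 | step 8 | 3-(benzyloxy)-5-bromo-4-formylphenyl 2-(benzyloxy)-6-bromo-4-methoxybenzoate | COc1cc(OCc2ccccc2)c(C(=O)Oc2cc(OCc3ccccc3)c(C=O)c(Br)c2)c(Br)c1
F7 | step 8 | 2-(benzyloxy)-4-{[2-(benzyloxy)-6-bromo-4-methoxybenzoyl]oxy}-6-bromobenzoic acid | COc1cc(OCc2ccccc2)c(C(=O)Oc2cc(OCc3ccccc3)c(C(=O)O)c(Br)c2)c(Br)c1
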